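## The problem

The target is a 2,3-dihydrobenzofuran. A benzene ring (ring A) carries an acetyl group at C5 and a hydroxyl at C6 and is fused through C3a and C7a to the oxygen ring (ring B), which holds both stereocentres. C2 (S) bears an isopropenyl group and C3 (S) bears the oxygen of a (Z)-2-(acetoxymethyl)but-2-enoate. The two substituents are cis, so the relative configuration has to be set kinetically and never allowed to equilibrate. The C3–O bond is the weak point: it is benzylic, ortho to O1 and para to the C6 oxygen, so acid can ionise it, a free para-phenoxide can expel the carboxylate, and loss of the acid across C2–C3 gives an aromatic benzofuran. The side chain is an angelate-type ester (methyl cis to the carbonyl) with an allylic acetate on the α-carbon; nucleophilic catalysts and heat can isomerise it to the more stable E form or displace the acetate with allylic transposition. The C6 hydroxyl is hydrogen-bonded to the acetyl carbonyl, and in the free resorcinol ketone this chelate steers electrophiles to the carbon between the two oxygens, not to the carbon that must become C3a. The feature that allows a short synthesis is that C3a is ortho to O1 and para to the C6 oxygen, hence a nucleophilic carbon, while C3, C2 and the three isopropenyl carbons map onto 2,3-epoxy-3-methylbutanal. The aldehyde carbon can be joined to C3a, the epoxide can be opened by O1, and the single stereocentre of the epoxy aldehyde can control C3 before it is itself inverted to give the cis ring.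

## Retrosynthesis

**23 ⇒ 22.** The first cut lies outside the skeleton: the C6 hydroxyl of 23 is traced to its 4-methoxybenzyl ether 22 (O–CH2 bond). An ether on this oxygen is wanted throughout. It breaks the chelate that would send the electrophile to the wrong aromatic carbon in the ring-forming step, and it removes the phenol that could expel the C3 ester or compete for the acylating agent. This ether can be removed last by neutral oxidation; acid, base, hydrogenolysis and zerovalent palladium would each attack the benzylic ester, the alkenes or the allylic acetate. The cost is four steps compared with a free-phenol route. The forward reaction must oxidise the benzyl group without touching C3–H or the isopropenyl group.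

**22 ⇒ 20.** The isopropenyl double bond is traced to the tertiary alcohol of 20. This retron is imposed by the ring-forming step, which necessarily leaves an oxygen on that carbon. The forward reaction, through sulfamate 21, must lose a methyl proton in preference to C2–H and must not ionise the neighbouring ester. Dehydration follows acylation so that only one hydroxyl is free when it is carried out.

**20 ⇒ 10 + 18.** Cutting the acyl–oxygen bond of the C3 ester gives diol 10 and acid 18. Cutting the alkyl–oxygen bond instead (displacement at C3 by a carboxylate) would pass the benzylic stereocentre through an ionisable intermediate; acyl transfer leaves it untouched. The cut removes seven carbons and the whole fragile side chain, which then meets the core only three steps from the end. The forward reaction, through mixed anhydride 19, must acylate a hindered secondary hydroxyl beside a tertiary one without moving the Z double bond.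

**10 ⇒ 4 + 7 (key disconnection).** Ring B of 10 is opened at two bonds at once, C3–C3a and O1–C2. Cutting O1–C7a would need an aryl ether synthesis on a halo-arene that must first be made. Cutting C2–C3 would leave two stereocentres to be set in an aldol-type union with no controlling element. The chosen pair detaches all five non-aromatic carbons as one piece, epoxy aldehyde 7, and leaves phenol 4, in which the future O1 and the future C3a are neighbours. In the forward sense aryloxide 8 must add through carbon to the aldehyde on the face dictated by the epoxide, giving anti epoxy alcohol 9. The phenoxide must then open the epoxide at its secondary carbon with inversion. The bicyclic diol is thereby reduced to an achiral arene and a five-carbon aldehyde with one stereocentre.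

**7 ⇒ 6 ⇒ 5.** Aldehyde 7 is traced through epoxy alcohol 6 to allylic alcohol 5 (the two C–O bonds of the epoxide). Tartrate-controlled epoxidation of the allylic alcohol is preferred to direct amine-catalysed epoxidation of the enal. It costs one more step, but the sense and level of induction are secure for a 3,3-disubstituted substrate, and the only stereocentre imported into the synthesis rests on it.

**4 ⇒ 3 ⇒ 2 ⇒ 1.** Phenol 4 comes from ketone 1 through 2 and 3 (O–C bonds only). The order is fixed by the reactivity of 1: the hydroxyl para to the acetyl group reacts first with any electrophile. It is therefore blocked as a pivalate (2), the chelated hydroxyl is benzylated (3), and the ester is removed.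

**18 ⇒ 16 ⇒ 14 ⇒ 13 ⇒ 11.** Acid 18 is the acetate of hydroxy acid 16 (obtained through mixed anhydride 17). The carboxyl carbon of 16 is disconnected (C–C bond) to alkenyl bromide 14 by way of dilithio species 15. The stable geometry of 2-substituted but-2-enoates has the methyl trans to the carboxyl group, the opposite of what is needed. The geometry is therefore set in bromo enal 13, whose stable isomer has bromine cis to methyl, and transferred to carbon by stereoretentive lithiation. 13 comes from enal 11 by bromination and elimination through dibromide 12, and reduction gives 14.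

## Roads not taken

**Alternative 1:** The cut runs through ring A, at C3a–C4 and C5–C6. A dihydrofuran carrying both stereocentres and an exocyclic silyl ketene acetal, diene A1, would undergo [4+2] cycloaddition with alkynone A2. Loss of the methoxy and trimethylsilyl groups from the adduct would give phenol A3 with acetyl and hydroxyl in place.
- Merits: the polarity of diene and dienophile fixes the substitution pattern of ring A with none of the ortho/ortho ambiguity that the chosen plan manages with a protecting group. The isopropenyl group is present from the start, so no dehydration is needed.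
- Weak points: A1 has an allylic silyloxy group at C3 that can be lost to give a furan, and a hydrolytically labile ketene acetal. Its cis pair of stereocentres must be built on a non-aromatic five-membered ring, which is a synthesis in its own right, so the stereochemical problem is moved, not solved. A3 still needs desilylation and acylation at C3 beside a free phenol.
- Comparison: the chosen plan is weaker on arene regiocontrol, but it reaches its ring-forming step from two partners that are each at most three steps from commercial material.

**Alternative 2:** Ring B is cut at O1–C2 in another sense: the oxygen is imagined to have migrated from the quaternary carbon of a chroman. The cis-3-hydroxy-4-acyloxy-2,2-dimethylchroman A4, already carrying the full side chain, would be converted into its secondary triflate. The ring oxygen displaces the triflate with inversion, the bond to the quaternary carbon breaks, and the tertiary cation loses a proton to give A5, the silyl ether of the target.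
- Merits: in two respects this road is better. The alkene is formed in the key step, so the separate dehydration and its regiochemical risk disappear. The chroman can be made by chromene formation and catalytic asymmetric oxidation, whose selectivity is well established.
- Weak points: the migrating atom is an aryl ether oxygen para to an acetyl group, a poor neighbouring group. The triflate has an antiperiplanar benzylic hydrogen at C4, so elimination to an enol ester or a hydride shift can compete. The cation can lose a proton in two directions. All of this must be survived by the finished side chain with its allylic acetate, and the cis diol must first be acylated selectively at the benzylic hydroxyl.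
- Comparison: the chosen plan accepts an extra dehydration step, but it forms both ring bonds under mild basic conditions before the fragile ester is attached.

**Alternative 3:** The cut is the C3–O bond alone. Dihydrobenzofuran A6, with C2 set and the tertiary alcohol masked as a tert-butyl carbonate, would be oxidised at an anode by two electrons to the para-quinone methide across C3a=C3. The carbonate carbonyl oxygen adds to C3, the tert-butyl group is lost, and the cis-fused cyclic carbonate A7 results.
- Merits: in stereocontrol this road is superior. The tether can reach C3 only from the face of the C2 substituent, so the cis relationship is a geometric necessity, whereas the chosen plan relies on an open Felkin–Anh transition state. C2 of A6 is also easy to set by asymmetric epoxidation of a prenylated phenol.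
- Weak points: the phenol to be oxidised is electron-poor and hydrogen-bonded to the acetyl group. The quinone methide has a hydrogen at C2 and can tautomerise irreversibly to the aromatic benzofuran before it is trapped. A tert-butyl carbonate of a tertiary alcohol is hard to make and fragments readily.
- Comparison: A7 must be hydrolysed to the free-phenol form of the diol that the chosen key step delivers directly, after which acylation (now beside a free C6 phenol) and dehydration follow as in the chosen route. The sequence is therefore longer by the steps needed to make A6 and to open A7.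

Key step: step 6

Remark: commercial crotonaldehyde 11 is taken as its E isomer; any Z isomer converges on the same bromo enal 13 in step 7.

## Route

Step 1
Reactants: 1 2,4-dihydroxyacetophenone
Product: 2 4-acetyl-3-hydroxyphenyl 2,2-dimethylpropanoate
Conditions: PivCl (1.05 equiv), Et3N, CH2Cl2, 0 °C
Reagents that add atoms: pivaloyl chloride, CC(C)(C)C(Cl)=O
Why: Chemoselective O-acylation; the hydroxyl para to the acetyl group is free and the more acidic, whereas the ortho hydroxyl is held in a hydrogen bond to the carbonyl and reacts far more slowly.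

Step 2
Reactants: 2 4-acetyl-3-hydroxyphenyl 2,2-dimethylpropanoate
Product: 3 4-acetyl-3-[(4-methoxybenzyl)oxy]phenyl 2,2-dimethylpropanoate
Conditions: 4-MeOC6H4CH2Cl, K2CO3, Bu4NI (cat.), DMF, 50 °C
Reagents that add atoms: 4-methoxybenzyl chloride, COc1ccc(CCl)cc1
Why: Williamson ether synthesis on the remaining chelated phenol; the hindered pivalate tolerates dry carbonate in DMF. The ether breaks the chelate that would otherwise steer electrophiles to the carbon between the two oxygens.

Step 3
Reactants: 3 4-acetyl-3-[(4-methoxybenzyl)oxy]phenyl 2,2-dimethylpropanoate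
Product: 4 1-{4-hydroxy-2-[(4-methoxybenzyl)oxy]phenyl}ethan-1-one
Conditions: K2CO3, MeOH, 23 °C
Reagents that add atoms: none
Why: Base-mediated transesterification of an activated aryl ester; the benzyl ether and the ketone are inert.

Step 4
Reactants: 5 3-methylbut-2-en-1-ol
Product: 6 [(2S)-3,3-dimethyloxiran-2-yl]methanol
Conditions: Ti(O-i-Pr)4 (cat.), L-(+)-diethyl tartrate (cat.), t-BuOOH, 4 Å MS, CH2Cl2, −20 °C
Reagents that add atoms: tert-butyl hydroperoxide, CC(C)(C)OO
Why: Sharpless asymmetric epoxidation of a primary allylic alcohol; with the L-(+)-tartrate the oxygen is delivered to the face that gives the (S)-epoxy alcohol. This sets the only stereocentre brought in from outside.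

Step 5
Reactants: 6 [(2S)-3,3-dimethyloxiran-2-yl]methanol
Product: 7 (2R)-3,3-dimethyloxirane-2-carbaldehyde
Conditions: TEMPO (cat.), PhI(OAc)2, CH2Cl2, 23 °C
Reagents that add atoms: none
Why: Oxoammonium-catalysed (TEMPO) oxidation of a primary alcohol under neutral, non-aqueous conditions; the epoxide carbon cannot enolise, so the stereocentre is safe (the descriptor changes from S to R only through the priority rules). The volatile aldehyde is used as a dried solution without chromatography.

Step 6
Reactants: 4 1-{4-hydroxy-2-[(4-methoxybenzyl)oxy]phenyl}ethan-1-one; 7 (2R)-3,3-dimethyloxirane-2-carbaldehyde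
Product: 10 1-{(2R,3S)-3-hydroxy-2-(2-hydroxypropan-2-yl)-6-[(4-methoxybenzyl)oxy]-2,3-dihydro-1-benzofuran-5-yl}ethan-1-one (cis diol), via titanium aryloxide 8 (not isolated), via anti epoxy alcohol 9 (not isolated)
Conditions: Ti(O-i-Pr)4 (1.05 equiv), toluene, 23 °C, i-PrOH removed in vacuo; 7 (1.3 equiv), toluene, −20 → 23 °C; then K2CO3, MeOH, 45 °C
Reagents that add atoms: none
Why: Proposed new method: ligand exchange gives aryloxide 8, whose tetravalent titanium binds the aldehyde oxygen of 7 and delivers the carbonyl carbon to the ortho carbon through a six-membered transition state (electrophilic aromatic substitution, then rearomatisation), forming C3–C3a and alkoxide 9; the closest known reaction type is the ortho-specific hydroxyalkylation of titanium and magnesium phenoxides with chiral α-alkoxy aldehydes, which has not been run with an α,β-epoxy aldehyde or an acyl-substituted phenoxide. Of the two ortho carbons, the one para to the benzyloxy group should react, because the other is flanked by two oxygen substituents and, with the chelate broken, no longer has enhanced enol character. The new C3 stereocentre is controlled by the epoxide carbon of 7: the non-chelating Ti(O-i-Pr)3 unit favours the polar Felkin–Anh arrangement with the epoxide C–O bond anti to the incoming arene, which should give the anti (3S) carbinol. Methanol and K2CO3 then strip the titanium and generate the free phenoxide, which opens the epoxide at the secondary carbon in a 5-exo-tet closure with inversion, as in the base-induced cyclisation of epoxidised ortho-prenylphenols, forming O1–C2 and ring B. Inversion of the (S)-epoxide carbon of an anti epoxy alcohol places the hydroxypropyl group and the C3 hydroxyl on the same face, so 10 is cis-(2R,3S). The step needs 5-exo over 6-endo selectivity, secured by a basic, titanium-free closure in which substitution at the tertiary carbon does not compete, and it needs a base weak enough to ionise only the phenol so that no Payne rearrangement intervenes.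

Step 7
Reactants: 11 (E)-but-2-enal
Product: 13 (Z)-2-bromobut-2-enal, via dibromo aldehyde 12 (not isolated)
Conditions: Br2, CH2Cl2, −10 °C; then Et3N, 0 → 23 °C
Reagents that add atoms: bromine, BrBr
Why: Anti addition of bromine to the enal, then base-induced loss of HBr through the acidic α-position, should give the more stable Z isomer with methyl cis to bromine and trans to the formyl group. This geometry later places the methyl group cis to the carboxyl carbon.

Step 8
Reactants: 13 (Z)-2-bromobut-2-enal
Product: 14 (Z)-2-bromobut-2-en-1-ol
Conditions: NaBH4, CeCl3·7H2O, MeOH, 0 °C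
Reagents that add atoms: none
Why: Luche 1,2-reduction of an enal; the double-bond geometry and the alkenyl bromide are untouched.

Step 9
Reactants: 14 (Z)-2-bromobut-2-en-1-ol
Product: 16 (Z)-2-(hydroxymethyl)but-2-enoic acid, via dilithio alkenyl alkoxide 15 (not isolated)
Conditions: n-BuLi (1 equiv), then t-BuLi (2.1 equiv), Et2O, −78 °C; CO2; aq. HCl
Reagents that add atoms: carbon dioxide, O=C=O
Why: Deprotonation of the alcohol and bromine–lithium exchange give a configurationally stable alkenyllithium, as known for 2-bromoallylic alkoxides. Carboxylation proceeds with retention, so the carboxyl group takes the place of bromine cis to the methyl group (Z, angelate-type geometry).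

Step 10
Reactants: 16 (Z)-2-(hydroxymethyl)but-2-enoic acid
Product: 18 (Z)-2-(acetoxymethyl)but-2-enoic acid, via mixed acetic anhydride 17 (not isolated)
Conditions: Ac2O, pyridine, 0 → 23 °C; then H2O, THF
Reagents that add atoms: acetic anhydride, CC(=O)OC(C)=O
Why: Acetylation of the primary alcohol; the mixed anhydride formed at the carboxyl group is hydrolysed on aqueous work-up. Pyridine is too weak a nucleophile to trigger allylic transposition or Z/E isomerisation.

Step 11
Reactants: 18 (Z)-2-(acetoxymethyl)but-2-enoic acid; 10 1-{(2R,3S)-3-hydroxy-2-(2-hydroxypropan-2-yl)-6-[(4-methoxybenzyl)oxy]-2,3-dihydro-1-benzofuran-5-yl}ethan-1-one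
Product: 20 (2R,3S)-5-acetyl-2-(2-hydroxypropan-2-yl)-6-[(4-methoxybenzyl)oxy]-2,3-dihydro-1-benzofuran-3-yl (Z)-2-(acetoxymethyl)but-2-enoate, via trichlorobenzoyl mixed anhydride 19 (not isolated)
Conditions: 2,4,6-Cl3C6H2COCl, Et3N, toluene, 0 °C; then 10, DMAP, 23 °C
Reagents that add atoms: none
Why: Yamaguchi esterification, a standard method for hindered, isomerisation-prone angelate-type acids. The secondary benzylic hydroxyl is acylated while the tertiary hydroxyl is inert, and C3 keeps its configuration because its C–O bond is not broken.

Step 12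
Reactants: 20 (2R,3S)-5-acetyl-2-(2-hydroxypropan-2-yl)-6-[(4-methoxybenzyl)oxy]-2,3-dihydro-1-benzofuran-3-yl (Z)-2-(acetoxymethyl)but-2-enoate
Product: 22 (2S,3S)-5-acetyl-6-[(4-methoxybenzyl)oxy]-2-(prop-1-en-2-yl)-2,3-dihydro-1-benzofuran-3-yl (Z)-2-(acetoxymethyl)but-2-enoate, via tertiary sulfamate 21 (not isolated)
Conditions: Burgess reagent (MeO2CNSO2NEt3), toluene, 23 → 50 °C
Reagents that add atoms: none
Why: Burgess dehydration of a tertiary alcohol through its sulfamate by syn elimination. A methyl hydrogen should be lost in preference to the single C2–H, which is deactivated by the ring oxygen, so the isopropenyl group forms without touching either stereocentre (the C2 descriptor changes from R to S only through the priority rules).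

Step 13
Reactants: 22 (2S,3S)-5-acetyl-6-[(4-methoxybenzyl)oxy]-2-(prop-1-en-2-yl)-2,3-dihydro-1-benzofuran-3-yl (Z)-2-(acetoxymethyl)but-2-enoate
Product: 23 (2S,3S)-5-acetyl-6-hydroxy-2-(prop-1-en-2-yl)-2,3-dihydro-1-benzofuran-3-yl (Z)-2-(acetoxymethyl)but-2-enoate (CNP0193314.1)
Conditions: DDQ, CH2Cl2/pH 7 phosphate buffer, 0 → 23 °C
Reagents that add atoms: none
Why: Oxidative cleavage of a 4-methoxybenzyl ether with DDQ in buffered wet CH2Cl2. The conditions are neutral, so the ionisable C3 ester, the allylic acetate and the Z enoate should survive, and the freed phenol is at once tied up in the hydrogen bond to the acetyl group.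

## Compound list

1 | 2,4-dihydroxyacetophenone | CC(=O)c1ccc(O)cc1O | starting material
2 | 4-acetyl-3-hydroxyphenyl 2,2-dimethylpropanoate | CC(=O)c1ccc(OC(=O)C(C)(C)C)cc1O | intermediate
3 | 4-acetyl-3-[(4-methoxybenzyl)oxy]phenyl 2,2-dimethylpropanoate | CC(=O)c1ccc(OC(=O)C(C)(C)C)cc1OCc1ccc(OC)cc1 | intermediate
4 | 1-{4-hydroxy-2-[(4-methoxybenzyl)oxy]phenyl}ethan-1-one | CC(=O)c1ccc(O)cc1OCc1ccc(OC)cc1 | intermediate
5 | 3-methylbut-2-en-1-ol | CC(C)=CCO | starting material
6 | [(2S)-3,3-dimethyloxiran-2-yl]methanol | OC[C@@H]1OC1(C)C | intermediate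
7 | (2R)-3,3-dimethyloxirane-2-carbaldehyde | O=C[C@@H]1OC1(C)C | intermediate
8 | triisopropoxytitanium 4-acetyl-3-[(4-methoxybenzyl)oxy]phenoxide, ArOTi(O-i-Pr)3 (not isolated) | CC(=O)c1ccc(O[Ti](OC(C)C)(OC(C)C)OC(C)C)cc1OCc1ccc(OC)cc1 | intermediate
9 | 1-{5-[(S)-[(2S)-3,3-dimethyloxiran-2-yl](hydroxy)methyl]-4-hydroxy-2-[(4-methoxybenzyl)oxy]phenyl}ethan-1-one, anti epoxy alcohol, present as its titanium chelate and then as its potassium phenoxide (not isolated) | CC(=O)c1cc([C@H](O)[C@@H]2OC2(C)C)c(O)cc1OCc1ccc(OC)cc1 | intermediate
10 | 1-{(2R,3S)-3-hydroxy-2-(2-hydroxypropan-2-yl)-6-[(4-methoxybenzyl)oxy]-2,3-dihydro-1-benzofuran-5-yl}ethan-1-one (cis) | CC(C)(O)[C@@H]1Oc2cc(OCc3ccc(OC)cc3)c(C(C)=O)cc2[C@@H]1O | intermediate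
11 | (E)-but-2-enal (crotonaldehyde) | C/C=C/C=O | starting material
12 | (2R*,3S*)-2,3-dibromobutanal, racemic anti-addition product (not isolated) | C[C@H](Br)[C@H](Br)C=O | intermediate
13 | (Z)-2-bromobut-2-enal | C/C=C(\Br)C=O | intermediate
14 | (Z)-2-bromobut-2-en-1-ol | C/C=C(\Br)CO | intermediate
15 | lithium (E)-2-lithiobut-2-en-1-olate, lithium cis to methyl (not isolated) | C/C=C(\[Li])CO[Li] | intermediate
16 | (Z)-2-(hydroxymethyl)but-2-enoic acid | C/C=C(\C(=O)O)CO | intermediate
17 | acetic (Z)-2-(acetoxymethyl)but-2-enoic anhydride (not isolated) | C/C=C(\C(=O)OC(C)=O)COC(C)=O | intermediate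
18 | (Z)-2-(acetoxymethyl)but-2-enoic acid | C/C=C(\C(=O)O)COC(C)=O | intermediate
19 | (Z)-2-(acetoxymethyl)but-2-enoic 2,4,6-trichlorobenzoic anhydride (not isolated) | C/C=C(\C(=O)OC(=O)c1c(Cl)cc(Cl)cc1Cl)COC(C)=O | intermediate
20 | (2R,3S)-5-acetyl-2-(2-hydroxypropan-2-yl)-6-[(4-methoxybenzyl)oxy]-2,3-dihydro-1-benzofuran-3-yl (Z)-2-(acetoxymethyl)but-2-enoate | CC(C)(O)[C@@H]1Oc2cc(OCc3ccc(OC)cc3)c(C(C)=O)cc2[C@@H]1OC(=O)/C(=C\C)COC(C)=O | intermediate
21 | triethylammonium N-(methoxycarbonyl)sulfamate ester of the tertiary alcohol of 20 (not isolated) | CC[NH+](CC)CC.COC(=O)[N-]S(=O)(=O)OC(C)(C)[C@@H]1Oc2cc(OCc3ccc(OC)cc3)c(C(C)=O)cc2[C@@H]1OC(=O)/C(=C\C)COC(C)=O | intermediate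
22 | (2S,3S)-5-acetyl-6-[(4-methoxybenzyl)oxy]-2-(prop-1-en-2-yl)-2,3-dihydro-1-benzofuran-3-yl (Z)-2-(acetoxymethyl)but-2-enoate | C=C(C)[C@@H]1Oc2cc(OCc3ccc(OC)cc3)c(C(C)=O)cc2[C@@H]1OC(=O)/C(=C\C)COC(C)=O | intermediate
23 | (2S,3S)-5-acetyl-6-hydroxy-2-(prop-1-en-2-yl)-2,3-dihydro-1-benzofuran-3-yl (Z)-2-(acetoxymethyl)but-2-enoate | C=C(C)[C@@H]1Oc2cc(O)c(C(C)=O)cc2[C@@H]1OC(=O)/C(=C\C)COC(C)=O | target

## Step count and risks

Total: 13 steps. Longest linear sequence: 7 steps (steps 1, 2, 3, 6, 11, 12, 13; the sequence from 11 through steps 7–10 is equally long).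

**Step 6 (key step, proposed new method).**
- Most likely failure: carbon–carbon bond formation is too slow, because the para-acetyl group lowers the nucleophilicity of the aryloxide. Lewis-acid-induced rearrangement or isopropoxide opening of the epoxy aldehyde would then win.
- Further risks: erosion of facial selectivity through partial chelation, and ring closure at the tertiary carbon if titanium is not fully removed before the base stage.
- Fallback (known reactions; sets out from 4 and 7, returns at 9 and 10): iodination of 4 with N-iodosuccinimide ortho to the hydroxyl gives 1-{4-hydroxy-5-iodo-2-[(4-methoxybenzyl)oxy]phenyl}ethan-1-one F1. Triisopropylsilyl triflate and Et3N silylate both the phenol and the methyl ketone, giving the aryl silyl ether and silyl enol ether triisopropyl{[1-{5-iodo-2-[(4-methoxybenzyl)oxy]-4-[(triisopropylsilyl)oxy]phenyl}ethenyl]oxy}silane F2, in which the ketone is masked. Iodine–lithium exchange with t-BuLi at −78 °C gives the aryllithium {4-[(4-methoxybenzyl)oxy]-2-[(triisopropylsilyl)oxy]-5-{1-[(triisopropylsilyl)oxy]ethenyl}phenyl}lithium F3, which adds to 7 in the Felkin–Anh sense, as aryllithiums do with α,β-epoxy aldehydes, to give (S)-[(2S)-3,3-dimethyloxiran-2-yl]{4-[(4-methoxybenzyl)oxy]-2-[(triisopropylsilyl)oxy]-5-{1-[(triisopropylsilyl)oxy]ethenyl}phenyl}methanol F4. Bu4NF removes both silyl groups, which restores the ketone and releases 9 as its phenoxide. K2CO3 in MeOH completes the closure to 10.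

**Step 11.**
- Most likely failure: Z to E isomerisation, or allylic displacement of the acetate, through reversible conjugate addition of DMAP to the activated acyl species. Slow acylation of the hindered cis hydroxyl makes both more likely.
- Fallback (sets out from 16 and 10, returns at 20): the acid is coupled without an allylic leaving group and the acetate is added afterwards. Silylation of 16 with t-BuMe2SiCl and imidazole gives tert-butyldimethylsilyl (Z)-2-{[(tert-butyldimethylsilyl)oxy]methyl}but-2-enoate F5, and K2CO3 in aqueous MeOH cleaves the silyl ester to (Z)-2-{[(tert-butyldimethylsilyl)oxy]methyl}but-2-enoic acid F6. Activation as (Z)-2-{[(tert-butyldimethylsilyl)oxy]methyl}but-2-enoic 2,4,6-trichlorobenzoic anhydride F7 and reaction with 10 give (2R,3S)-5-acetyl-2-(2-hydroxypropan-2-yl)-6-[(4-methoxybenzyl)oxy]-2,3-dihydro-1-benzofuran-3-yl (Z)-2-{[(tert-butyldimethylsilyl)oxy]methyl}but-2-enoate F8. HF·pyridine frees the primary alcohol, (2R,3S)-5-acetyl-2-(2-hydroxypropan-2-yl)-6-[(4-methoxybenzyl)oxy]-2,3-dihydro-1-benzofuran-3-yl (Z)-2-(hydroxymethyl)but-2-enoate F9. Acetic anhydride in pyridine acetylates it selectively beside the tertiary hydroxyl to give 20.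

**Step 12.**
- Most likely failure: proton loss toward C2 to give an enol ether; participation of the cis C3 acyloxy group in the ionising tertiary sulfamate, leading to acyl migration; or thermal loss of the C3 ester with aromatisation.
- Fallback (sets out from 10, returns at 22): the elimination is done before the ester exists. Et3SiCl and imidazole silylate the secondary hydroxyl of 10 to give 1-{(2R,3S)-2-(2-hydroxypropan-2-yl)-6-[(4-methoxybenzyl)oxy]-3-[(triethylsilyl)oxy]-2,3-dihydro-1-benzofuran-5-yl}ethan-1-one F10. SOCl2 in pyridine at low temperature eliminates through an anti E2 pathway with an external base, which the silyl ether tolerates, to give 1-{(2S,3S)-6-[(4-methoxybenzyl)oxy]-2-(prop-1-en-2-yl)-3-[(triethylsilyl)oxy]-2,3-dihydro-1-benzofuran-5-yl}ethan-1-one F11. HF·pyridine gives 1-{(2S,3S)-3-hydroxy-6-[(4-methoxybenzyl)oxy]-2-(prop-1-en-2-yl)-2,3-dihydro-1-benzofuran-5-yl}ethan-1-one F12, whose single hydroxyl is esterified with 18 through 19 under the conditions of step 11 to give 22.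

**Step 13.**
- Most likely failure: hydride abstraction from a benzyl ether on an electron-poor aryl oxygen is slow. Longer exposure would invite oxidation at the benzylic C3–H or acid-induced ionisation of the C3 ester by the hydroquinone formed.
- Fallback (sets out from 20, returns at 23): the order of the last two steps is reversed, so that the oxidant meets neither the isopropenyl group nor the finished target. DDQ cleavage of the ether in 20 gives (2R,3S)-5-acetyl-6-hydroxy-2-(2-hydroxypropan-2-yl)-2,3-dihydro-1-benzofuran-3-yl (Z)-2-(acetoxymethyl)but-2-enoate F13. Burgess dehydration of F13, in which the phenol is expected to be spared because it is locked in the hydrogen bond to the acetyl group, gives 23.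

## Further compounds

F1 | step 6 | 1-{4-hydroxy-5-iodo-2-[(4-methoxybenzyl)oxy]phenyl}ethan-1-one | CC(=O)c1cc(I)c(O)cc1OCc1ccc(OC)cc1
F2 | step 6 | triisopropyl{[1-{5-iodo-2-[(4-methoxybenzyl)oxy]-4-[(triisopropylsilyl)oxy]phenyl}ethenyl]oxy}silane | C=C(O[Si](C(C)C)(C(C)C)C(C)C)c1cc(I)c(O[Si](C(C)C)(C(C)C)C(C)C)cc1OCc1ccc(OC)cc1
F3 | step 6 | {4-[(4-methoxybenzyl)oxy]-2-[(triisopropylsilyl)oxy]-5-{1-[(triisopropylsilyl)oxy]ethenyl}phenyl}lithium | [Li]c1cc(C(=C)O[Si](C(C)C)(C(C)C)C(C)C)c(OCc2ccc(OC)cc2)cc1O[Si](C(C)C)(C(C)C)C(C)C
F4 | step 6 | (S)-[(2S)-3,3-dimethyloxiran-2-yl]{4-[(4-methoxybenzyl)oxy]-2-[(triisopropylsilyl)oxy]-5-{1-[(triisopropylsilyl)oxy]ethenyl}phenyl}methanol | C=C(O[Si](C(C)C)(C(C)C)C(C)C)c1cc([C@H](O)[C@@H]2OC2(C)C)c(O[Si](C(C)C)(C(C)C)C(C)C)cc1OCc1ccc(OC)cc1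
F5 | step 11 | tert-butyldimethylsilyl (Z)-2-{[(tert-butyldimethylsilyl)oxy]methyl}but-2-enoate | C/C=C(\C(=O)O[Si](C)(C)C(C)(C)C)CO[Si](C)(C)C(C)(C)C
F6 | step 11 | (Z)-2-{[(tert-butyldimethylsilyl)oxy]methyl}but-2-enoic acid | C/C=C(\C(=O)O)CO[Si](C)(C)C(C)(C)C
F7 | step 11 | (Z)-2-{[(tert-butyldimethylsilyl)oxy]methyl}but-2-enoic 2,4,6-trichlorobenzoic anhydride | C/C=C(\C(=O)OC(=O)c1c(Cl)cc(Cl)cc1Cl)CO[Si](C)(C)C(C)(C)C
F8 | step 11 | (2R,3S)-5-acetyl-2-(2-hydroxypropan-2-yl)-6-[(4-methoxybenzyl)oxy]-2,3-dihydro-1-benzofuran-3-yl (Z)-2-{[(tert-butyldimethylsilyl)oxy]methyl}but-2-enoate | CC(C)(O)[C@@H]1Oc2cc(OCc3ccc(OC)cc3)c(C(C)=O)cc2[C@@H]1OC(=O)/C(=C\C)CO[Si](C)(C)C(C)(C)C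
F9 | step 11 | (2R,3S)-5-acetyl-2-(2-hydroxypropan-2-yl)-6-[(4-methoxybenzyl)oxy]-2,3-dihydro-1-benzofuran-3-yl (Z)-2-(hydroxymethyl)but-2-enoate | CC(C)(O)[C@@H]1Oc2cc(OCc3ccc(OC)cc3)c(C(C)=O)cc2[C@@H]1OC(=O)/C(=C\C)CO
F10 | step 12 | 1-{(2R,3S)-2-(2-hydroxypropan-2-yl)-6-[(4-methoxybenzyl)oxy]-3-[(triethylsilyl)oxy]-2,3-dihydro-1-benzofuran-5-yl}ethan-1-one | CC(C)(O)[C@@H]1Oc2cc(OCc3ccc(OC)cc3)c(C(C)=O)cc2[C@@H]1O[Si](CC)(CC)CC
F11 | step 12 | 1-{(2S,3S)-6-[(4-methoxybenzyl)oxy]-2-(prop-1-en-2-yl)-3-[(triethylsilyl)oxy]-2,3-dihydro-1-benzofuran-5-yl}ethan-1-one | C=C(C)[C@@H]1Oc2cc(OCc3ccc(OC)cc3)c(C(C)=O)cc2[C@@H]1O[Si](CC)(CC)CC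
F12 | step 12 | 1-{(2S,3S)-3-hydroxy-6-[(4-methoxybenzyl)oxy]-2-(prop-1-en-2-yl)-2,3-dihydro-1-benzofuran-5-yl}ethan-1-one | C=C(C)[C@@H]1Oc2cc(OCc3ccc(OC)cc3)c(C(C)=O)cc2[C@@H]1O
F13 | step 13 | (2R,3S)-5-acetyl-6-hydroxy-2-(2-hydroxypropan-2-yl)-2,3-dihydro-1-benzofuran-3-yl (Z)-2-(acetoxymethyl)but-2-enoate | CC(C)(O)[C@@H]1Oc2cc(O)c(C(C)=O)cc2[C@@H]1OC(=O)/C(=C\C)COC(C)=O
A1 | alternative 1 | (2S,3S)-3-[(tert-butyldimethylsilyl)oxy]-5-[2-methoxy-2-(trimethylsilyloxy)ethenyl]-2-(prop-1-en-2-yl)-2,3-dihydrofuran (ketene acetal geometry not defined) | C=C(C)[C@@H]1OC(C=C(OC)O[Si](C)(C)C)=C[C@@H]1O[Si](C)(C)C(C)(C)C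
A2 | alternative 1 | but-3-yn-2-one | CC(=O)C#C
A3 | alternative 1 | 1-{(2S,3S)-3-[(tert-butyldimethylsilyl)oxy]-6-hydroxy-2-(prop-1-en-2-yl)-2,3-dihydro-1-benzofuran-5-yl}ethan-1-one | C=C(C)[C@@H]1Oc2cc(O)c(C(C)=O)cc2[C@@H]1O[Si](C)(C)C(C)(C)C
A4 | alternative 2 | (3S,4S)-6-acetyl-7-[(tert-butyldimethylsilyl)oxy]-3-hydroxy-2,2-dimethyl-3,4-dihydro-2H-chromen-4-yl (Z)-2-(acetoxymethyl)but-2-enoate (cis) | CC1(C)Oc2cc(O[Si](C)(C)C(C)(C)C)c(C(C)=O)cc2[C@H](OC(=O)/C(=C\C)COC(C)=O)[C@@H]1O
A5 | alternative 2 | (2S,3S)-5-acetyl-6-[(tert-butyldimethylsilyl)oxy]-2-(prop-1-en-2-yl)-2,3-dihydro-1-benzofuran-3-yl (Z)-2-(acetoxymethyl)but-2-enoate | C=C(C)[C@@H]1Oc2cc(O[Si](C)(C)C(C)(C)C)c(C(C)=O)cc2[C@@H]1OC(=O)/C(=C\C)COC(C)=O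
A6 | alternative 3 | tert-butyl 2-[(2R)-5-acetyl-6-hydroxy-2,3-dihydro-1-benzofuran-2-yl]propan-2-yl carbonate | CC(C)(C)OC(=O)OC(C)(C)[C@H]1Cc2cc(C(C)=O)c(O)cc2O1
A7 | alternative 3 | cis-fused cyclic carbonate bridging O3 and the tertiary oxygen of (2R,3S)-5-acetyl-2-(2-hydroxypropan-2-yl)-2,3-dihydro-1-benzofuran-3,6-diol | CC1(C)OC(=O)O[C@H]2c3cc(C(C)=O)c(O)cc3O[C@@H]12
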